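## Retrosynthetic overview

- The strategy rests on one feature. In the cis-fused bicycle, C4 is a CH2 between the oxygenated C3 and the fusion carbon C4a of the piperidine ring (N1–C2–C3–C4–C4a–C8a). C5 of the carbocycle (C4a–C5–C6–C7–C8–C8a) holds the side chain cis to C4. C4–C4a can therefore come from a C4 radical and C5–H from hydrogen-atom transfer.
- Endgame: the ester C–O bond (acid 20 + N-Boc alcohol 19), N–S cleavage, and the C3 carbinol from ketone 16 by hydride addition.
- Key disconnection: C4–C4a of 16 leads back to iodomethyl ketone 15. The carbocycle is present from the start; the piperidinone is the only ring formed, by 6-exo radical closure.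
- 15 comes from ester 13 by one-carbon homologation; 13 comes from N–C8a formation (Mitsunobu inversion) between (1S)-allylic alcohol 10 and N-tosyl-D-alanine ester 12.
- 10 comes from enone 9, made by C5–C1′ coupling (B-alkyl Suzuki) of 3-iodocyclohex-2-enone 6 with alkene 4, itself from (R)-2-propyloxirane 1 and allylmagnesium bromide 2.

Key step: step 10

Remark 1: the alkene carbon next to the nitrogen-bearing carbon must be unsubstituted (it becomes C4a), and the side chain must sit on the far alkene carbon (it becomes C5). The cyclization substrate is therefore a 3-alkylcyclohex-2-en-1-yl amine, and its ring is built from a β-iodo enone (from cyclohexane-1,3-dione), not from an α-iodo enone.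

Remark 2: D-alanine methyl ester is taken as its commercial hydrochloride. Locants C2–C8a are those of the decahydroquinoline, C1′–C8′ those of the octyl chain. Ketone 16 can epimerize at C2 and would be reduced without storage.

## Route

Step 1
Reactants: 1 (R)-2-propyloxirane; 2 allylmagnesium bromide
Product: 3 (4R)-oct-7-en-4-ol
Conditions: CuI (10 mol%), THF/Et2O, −30 °C → 0 °C; then 1 M HCl
Reagents that add atoms: none
Why: Copper-catalysed Grignard opening of a terminal epoxide takes place at the unsubstituted carbon by SN2 attack, so the C–O stereocentre of 1 is carried unchanged into the (4R) carbinol that becomes C5′.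

Step 2
Reactants: 3 (4R)-oct-7-en-4-ol
Product: 4 tert-butyl(dimethyl)[(4R)-oct-7-en-4-yloxy]silane
Conditions: TBSCl, imidazole, DMF, rt
Reagents that add atoms: tert-butyldimethylsilyl chloride, CC(C)(C)[Si](C)(C)Cl
Why: Silylation of a secondary alcohol with TBSCl and imidazole is routine, and the silyl ether should survive every later step up to the final acid treatment.

Step 3
Reactants: 5 cyclohexane-1,3-dione
Product: 6 3-iodocyclohex-2-en-1-one
Conditions: PPh3, I2, Et3N, MeCN, rt
Reagents that add atoms: iodine, II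
Why: Phosphonium activation of the enol oxygen of the 1,3-dione followed by addition–elimination of iodide is a standard conversion of cyclic 1,3-diketones into β-iodo enones.

Step 4
Reactants: 4 tert-butyl(dimethyl)[(4R)-oct-7-en-4-yloxy]silane; 7 9-borabicyclo[3.3.1]nonane (9-BBN); 6 3-iodocyclohex-2-en-1-one
Product: 9 3-[(5R)-5-{[tert-butyl(dimethyl)silyl]oxy}octyl]cyclohex-2-en-1-one, via B-alkyl-9-BBN adduct 8 (not isolated)
Conditions: 4, 9-BBN, THF, 0 °C → rt; then 6, PdCl2(dppf)·CH2Cl2 (5 mol%), AsPh3 (5 mol%), Cs2CO3, DMF/H2O, rt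
Reagents that add atoms: none
Why: Hydroboration of the terminal alkene by 9-BBN puts boron on the terminal carbon, and B-alkyl Suzuki–Miyaura coupling of this borane with the β-iodo enone (divalent palladium precatalyst, reduced in the flask to zerovalent palladium) places the chain on C3 of the enone, the carbon that becomes C5.

Step 5
Reactants: 9 3-[(5R)-5-{[tert-butyl(dimethyl)silyl]oxy}octyl]cyclohex-2-en-1-one
Product: 10 (1S)-3-[(5R)-5-{[tert-butyl(dimethyl)silyl]oxy}octyl]cyclohex-2-en-1-ol
Conditions: (R)-1-methyl-3,3-diphenyltetrahydro-1H,3H-pyrrolo[1,2-c][1,3,2]oxazaborole (20 mol%), catecholborane, PhMe, −78 °C; then MeOH, aq NaOH wash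
Reagents that add atoms: none
Why: Corey–Bakshi–Shibata reduction delivers hydride 1,2 to the carbonyl face fixed by the oxazaborolidine, with the alkenyl arm acting as the larger group, so the (R)-catalyst should set the (1S) carbinol, and catecholborane at low temperature leaves the ring alkene alone.

Step 6
Reactants: 11 D-alanine methyl ester hydrochloride
Product: 12 methyl N-[(4-methylphenyl)sulfonyl]-D-alaninate
Conditions: TsCl, Et3N, CH2Cl2, 0 °C → rt
Reagents that add atoms: 4-methylbenzenesulfonyl chloride, Cc1ccc(cc1)S(Cl)(=O)=O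
Why: Sulfonylation of the primary amine with TsCl and a tertiary amine base is routine and does not touch the α-stereocentre that becomes C2.

Step 7
Reactants: 10 (1S)-3-[(5R)-5-{[tert-butyl(dimethyl)silyl]oxy}octyl]cyclohex-2-en-1-ol; 12 methyl N-[(4-methylphenyl)sulfonyl]-D-alaninate
Product: 13 methyl N-{(1R)-3-[(5R)-5-{[tert-butyl(dimethyl)silyl]oxy}octyl]cyclohex-2-en-1-yl}-N-[(4-methylphenyl)sulfonyl]-D-alaninate
Conditions: PPh3, DIAD, THF, 0 °C → rt
Reagents that add atoms: none
Why: Mitsunobu N-alkylation of the acidic sulfonamide N–H by the activated allylic alcohol proceeds by SN2 displacement with inversion, turning (1S)-10 into the (1R) C–N centre that becomes C8a, while SN2′ attack is disfavoured because it would have to form a C–N bond at the fully substituted alkene carbon.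

Step 8
Reactants: 13 methyl N-{(1R)-3-[(5R)-5-{[tert-butyl(dimethyl)silyl]oxy}octyl]cyclohex-2-en-1-yl}-N-[(4-methylphenyl)sulfonyl]-D-alaninate
Product: 14 N-[(2R)-4-chloro-3-oxobutan-2-yl]-N-{(1R)-3-[(5R)-5-{[tert-butyl(dimethyl)silyl]oxy}octyl]cyclohex-2-en-1-yl}-4-methylbenzenesulfonamide
Conditions: ICH2Cl, MeLi·LiBr, THF, −78 °C; then AcOH, −78 °C → rt
Reagents that add atoms: chloroiodomethane, ClCI
Why: Chloromethyllithium, formed in the flask by iodine–lithium exchange in the presence of the ester, adds once to the ester carbonyl and the α-chloro ketone is released only on the acidic quench (one-carbon homologation of an ester with a halomethyl carbenoid), and at −78 °C exchange and addition should outrun enolization of the nitrogen-bearing stereocentre.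

Step 9
Reactants: 14 N-[(2R)-4-chloro-3-oxobutan-2-yl]-N-{(1R)-3-[(5R)-5-{[tert-butyl(dimethyl)silyl]oxy}octyl]cyclohex-2-en-1-yl}-4-methylbenzenesulfonamide
Product: 15 N-{(1R)-3-[(5R)-5-{[tert-butyl(dimethyl)silyl]oxy}octyl]cyclohex-2-en-1-yl}-N-[(2R)-4-iodo-3-oxobutan-2-yl]-4-methylbenzenesulfonamide
Conditions: NaI, acetone, rt, dark
Reagents that add atoms: sodium iodide, [Na+].[I-]
Why: Finkelstein exchange at the activated α-keto carbon is fast in acetone and is driven by precipitation of NaCl, giving the weak C–I bond needed for clean radical generation.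

Step 10
Reactants: 15 N-{(1R)-3-[(5R)-5-{[tert-butyl(dimethyl)silyl]oxy}octyl]cyclohex-2-en-1-yl}-N-[(2R)-4-iodo-3-oxobutan-2-yl]-4-methylbenzenesulfonamide
Product: 16 (2R,4aS,5S,8aR)-5-[(5R)-5-{[tert-butyl(dimethyl)silyl]oxy}octyl]-2-methyl-1-[(4-methylphenyl)sulfonyl]octahydroquinolin-3(2H)-one
Conditions: (Me3Si)3SiH (1.5 equiv) and AIBN (0.3 equiv) added by syringe pump over 8 h, degassed PhMe (5 mM in 15), 80 °C
Reagents that add atoms: none
Why: AIBN-derived radicals start a chain in which the silyl radical abstracts iodine from 15 to give an electrophilic α-keto radical at C4, which adds to C4a, the unsubstituted carbon of the trisubstituted ring alkene, and the resulting tertiary C5 radical takes hydrogen from (Me3Si)3SiH and regenerates the silyl radical. The closest known reaction type is the 6-exo-trig cyclization of α-carbonyl radicals made from α-halo ketones under silane or stannane chain conditions, together with cis-selective 6-exo closures onto N-cyclohex-2-enyl tethers. The piperidin-3-one ring (N1–C2–C3–C4–C4a–C8a) closes in the 6-exo-trig mode by formation of C4–C4a; the 7-endo mode is shut off because it would have to attack the fully substituted C5 and leave a secondary radical. C4a is set by the C8a stereocentre: the three-atom tether from nitrogen reaches C4a along the axial trajectory of the cyclohexene half-chair on the face of the C8a–N bond, whereas a trans fusion would need a boat-like transition state, so the fusion should be cis. C5 is set in the hydrogen-atom transfer: the silane should approach the planar C5 radical axially and anti to the axial C4–C4a bond on the neighbouring carbon, which leaves the side chain equatorial and cis to C4. The step needs exo regioselectivity, cis fusion and anti hydrogen delivery, which the C5 substituent and the C8a centre secure, and it needs ring closure to outrun direct reduction and 1,5-hydrogen shift from C8a, which high dilution and slow silane addition are meant to secure.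

Step 11
Reactants: 16 (2R,4aS,5S,8aR)-5-[(5R)-5-{[tert-butyl(dimethyl)silyl]oxy}octyl]-2-methyl-1-[(4-methylphenyl)sulfonyl]octahydroquinolin-3(2H)-one
Product: 17 (2R,3R,4aS,5S,8aR)-5-[(5R)-5-{[tert-butyl(dimethyl)silyl]oxy}octyl]-2-methyl-1-[(4-methylphenyl)sulfonyl]decahydroquinolin-3-ol
Conditions: LiBH(s-Bu)3, THF, −78 °C; then H2O
Reagents that add atoms: none
Why: LiBH(s-Bu)3 should add to C3 from the face opposite the C2 methyl group (equatorial attack on the piperidinone chair that best accommodates the carbocycle and side chain), giving the axial (3R) alcohol cis to the methyl group, as is typical for bulky-hydride reduction of N-protected 2-alkylpiperidin-3-ones.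

Step 12
Reactants: 17 (2R,3R,4aS,5S,8aR)-5-[(5R)-5-{[tert-butyl(dimethyl)silyl]oxy}octyl]-2-methyl-1-[(4-methylphenyl)sulfonyl]decahydroquinolin-3-ol
Product: 18 (2R,3R,4aS,5S,8aR)-5-[(5R)-5-{[tert-butyl(dimethyl)silyl]oxy}octyl]-2-methyldecahydroquinolin-3-ol
Conditions: NaC10H8 (sodium naphthalenide, stock solution in DME, excess), DME, −78 °C; then H2O
Reagents that add atoms: none
Why: Single-electron reduction of the arenesulfonyl group by NaC10H8 cleaves the N–S bond (reductive desulfonylation) without affecting the silyl ether or any stereocentre.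

Step 13
Reactants: 18 (2R,3R,4aS,5S,8aR)-5-[(5R)-5-{[tert-butyl(dimethyl)silyl]oxy}octyl]-2-methyldecahydroquinolin-3-ol
Product: 19 tert-butyl (2R,3R,4aS,5S,8aR)-5-[(5R)-5-{[tert-butyl(dimethyl)silyl]oxy}octyl]-3-hydroxy-2-methyloctahydroquinoline-1(2H)-carboxylate
Conditions: Boc2O, Et3N, THF, 50 °C
Reagents that add atoms: di-tert-butyl dicarbonate, CC(C)(C)OC(=O)OC(=O)OC(C)(C)C
Why: Carbamate formation with Boc2O is selective for the secondary amine over the secondary alcohol when no acyl-transfer catalyst is present, masking nitrogen for the esterification.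

Step 14
Reactants: 20 (2E,4E)-octa-2,4-dienoic acid; 21 2,4,6-trichlorobenzoyl chloride; 19 tert-butyl (2R,3R,4aS,5S,8aR)-5-[(5R)-5-{[tert-butyl(dimethyl)silyl]oxy}octyl]-3-hydroxy-2-methyloctahydroquinoline-1(2H)-carboxylate
Product: 23 tert-butyl (2R,3R,4aS,5S,8aR)-5-[(5R)-5-{[tert-butyl(dimethyl)silyl]oxy}octyl]-2-methyl-3-{[(2E,4E)-octa-2,4-dienoyl]oxy}octahydroquinoline-1(2H)-carboxylate, via mixed anhydride 22 (not isolated)
Conditions: 20, 21, Et3N, THF, rt; then 19, DMAP, PhMe, rt → 50 °C
Reagents that add atoms: none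
Why: Yamaguchi esterification, in which DMAP attacks the mixed anhydride at the less hindered dienoyl carbonyl and the acylpyridinium salt esterifies the hindered axial C3 hydroxyl with retention at C3 and without moving the diene geometry.

Step 15
Reactants: 23 tert-butyl (2R,3R,4aS,5S,8aR)-5-[(5R)-5-{[tert-butyl(dimethyl)silyl]oxy}octyl]-2-methyl-3-{[(2E,4E)-octa-2,4-dienoyl]oxy}octahydroquinoline-1(2H)-carboxylate
Product: 24 (2R,3R,4aS,5S,8aR)-5-[(5R)-5-hydroxyoctyl]-2-methyldecahydroquinolin-3-yl (2E,4E)-octa-2,4-dienoate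
Conditions: TFA/CH2Cl2/H2O (10:10:1), 0 °C → rt; then aq NaHCO3
Reagents that add atoms: none
Why: Aqueous TFA removes the tert-butyl carbamate (loss of 2-methylpropene and CO2) and hydrolyses the secondary silyl ether in one operation, while the dienoate ester and all stereocentres are stable to acid, and basic work-up gives the free amine.

## Compound list

1 | (R)-2-propyloxirane | CCC[C@@H]1CO1 | starting material
2 | allylmagnesium bromide | C=CC[Mg]Br | starting material
3 | (4R)-oct-7-en-4-ol | C=CCC[C@H](O)CCC | intermediate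
4 | tert-butyl(dimethyl)[(4R)-oct-7-en-4-yloxy]silane | C=CCC[C@H](O[Si](C)(C)C(C)(C)C)CCC | intermediate
5 | cyclohexane-1,3-dione | O=C1CCCC(=O)C1 | starting material
6 | 3-iodocyclohex-2-en-1-one | O=C1C=C(I)CCC1 | intermediate
7 | 9-borabicyclo[3.3.1]nonane (9-BBN) | B1C2CCCC1CCC2 | starting material
8 | 9-[(5R)-5-{[tert-butyl(dimethyl)silyl]oxy}octyl]-9-borabicyclo[3.3.1]nonane (formed in the flask, not isolated) | CCC[C@@H](O[Si](C)(C)C(C)(C)C)CCCCB1C2CCCC1CCC2 | intermediate
9 | 3-[(5R)-5-{[tert-butyl(dimethyl)silyl]oxy}octyl]cyclohex-2-en-1-one | O=C1C=C(CCCC[C@H](O[Si](C)(C)C(C)(C)C)CCC)CCC1 | intermediate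
10 | (1S)-3-[(5R)-5-{[tert-butyl(dimethyl)silyl]oxy}octyl]cyclohex-2-en-1-ol | O[C@H]1CCCC(CCCC[C@H](O[Si](C)(C)C(C)(C)C)CCC)=C1 | intermediate
11 | D-alanine methyl ester hydrochloride | C[C@@H](N)C(=O)OC.Cl | starting material
12 | methyl N-[(4-methylphenyl)sulfonyl]-D-alaninate | C[C@@H](NS(=O)(=O)c1ccc(C)cc1)C(=O)OC | intermediate
13 | methyl N-{(1R)-3-[(5R)-5-{[tert-butyl(dimethyl)silyl]oxy}octyl]cyclohex-2-en-1-yl}-N-[(4-methylphenyl)sulfonyl]-D-alaninate | COC(=O)[C@@H](C)N(S(=O)(=O)c1ccc(C)cc1)[C@@H]1CCCC(CCCC[C@H](O[Si](C)(C)C(C)(C)C)CCC)=C1 | intermediate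
14 | N-[(2R)-4-chloro-3-oxobutan-2-yl]-N-{(1R)-3-[(5R)-5-{[tert-butyl(dimethyl)silyl]oxy}octyl]cyclohex-2-en-1-yl}-4-methylbenzenesulfonamide | ClCC(=O)[C@@H](C)N(S(=O)(=O)c1ccc(C)cc1)[C@@H]1CCCC(CCCC[C@H](O[Si](C)(C)C(C)(C)C)CCC)=C1 | intermediate
15 | N-{(1R)-3-[(5R)-5-{[tert-butyl(dimethyl)silyl]oxy}octyl]cyclohex-2-en-1-yl}-N-[(2R)-4-iodo-3-oxobutan-2-yl]-4-methylbenzenesulfonamide | ICC(=O)[C@@H](C)N(S(=O)(=O)c1ccc(C)cc1)[C@@H]1CCCC(CCCC[C@H](O[Si](C)(C)C(C)(C)C)CCC)=C1 | intermediate
16 | (2R,4aS,5S,8aR)-5-[(5R)-5-{[tert-butyl(dimethyl)silyl]oxy}octyl]-2-methyl-1-[(4-methylphenyl)sulfonyl]octahydroquinolin-3(2H)-one | O=C1C[C@H]2[C@@H](CCCC[C@H](O[Si](C)(C)C(C)(C)C)CCC)CCC[C@H]2N(S(=O)(=O)c2ccc(C)cc2)[C@@H]1C | intermediate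
17 | (2R,3R,4aS,5S,8aR)-5-[(5R)-5-{[tert-butyl(dimethyl)silyl]oxy}octyl]-2-methyl-1-[(4-methylphenyl)sulfonyl]decahydroquinolin-3-ol | O[C@@H]1C[C@H]2[C@@H](CCCC[C@H](O[Si](C)(C)C(C)(C)C)CCC)CCC[C@H]2N(S(=O)(=O)c2ccc(C)cc2)[C@@H]1C | intermediate
18 | (2R,3R,4aS,5S,8aR)-5-[(5R)-5-{[tert-butyl(dimethyl)silyl]oxy}octyl]-2-methyldecahydroquinolin-3-ol | O[C@@H]1C[C@H]2[C@@H](CCCC[C@H](O[Si](C)(C)C(C)(C)C)CCC)CCC[C@H]2N[C@@H]1C | intermediate
19 | tert-butyl (2R,3R,4aS,5S,8aR)-5-[(5R)-5-{[tert-butyl(dimethyl)silyl]oxy}octyl]-3-hydroxy-2-methyloctahydroquinoline-1(2H)-carboxylate | O[C@@H]1C[C@H]2[C@@H](CCCC[C@H](O[Si](C)(C)C(C)(C)C)CCC)CCC[C@H]2N(C(=O)OC(C)(C)C)[C@@H]1C | intermediate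
20 | (2E,4E)-octa-2,4-dienoic acid | CCC/C=C/C=C/C(=O)O | starting material
21 | 2,4,6-trichlorobenzoyl chloride | O=C(Cl)c1c(Cl)cc(Cl)cc1Cl | starting material
22 | (2E,4E)-octa-2,4-dienoic 2,4,6-trichlorobenzoic anhydride (formed in the flask, not isolated) | CCC/C=C/C=C/C(=O)OC(=O)c1c(Cl)cc(Cl)cc1Cl | intermediate
23 | tert-butyl (2R,3R,4aS,5S,8aR)-5-[(5R)-5-{[tert-butyl(dimethyl)silyl]oxy}octyl]-2-methyl-3-{[(2E,4E)-octa-2,4-dienoyl]oxy}octahydroquinoline-1(2H)-carboxylate | CCC/C=C/C=C/C(=O)O[C@@H]1C[C@H]2[C@@H](CCCC[C@H](O[Si](C)(C)C(C)(C)C)CCC)CCC[C@H]2N(C(=O)OC(C)(C)C)[C@@H]1C | intermediate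
24 | (2R,3R,4aS,5S,8aR)-5-[(5R)-5-hydroxyoctyl]-2-methyldecahydroquinolin-3-yl (2E,4E)-octa-2,4-dienoate | CCC/C=C/C=C/C(=O)O[C@@H]1C[C@H]2[C@@H](CCCC[C@H](O)CCC)CCC[C@H]2N[C@@H]1C | target

## Step count

Total steps: 15.
Longest linear sequence: 13 steps (steps 1, 2, 4, 5, 7, 8, 9, 10, 11, 12, 13, 14, 15, from (R)-2-propyloxirane).

## Steps most likely to fail, with fallbacks

**Step 10 (radical cyclization).** The C4 radical may be reduced by the silane, or may take the C8a hydrogen by 1,5-shift, before it closes the ring; hydrogen delivery to C5 may also be poorly face-selective. The fallback changes from a reductive chain to a xanthate group-transfer cyclization, which has no hydrogen donor in the flask during ring closure. It sets out from chloromethyl ketone 14. Displacement of chloride with potassium O-ethyl xanthate (KS2COEt, acetone, 0 °C) should give O-ethyl S-[(3R)-3-({(1R)-3-[(5R)-5-{[tert-butyl(dimethyl)silyl]oxy}octyl]cyclohex-2-en-1-yl}[(4-methylphenyl)sulfonyl]amino)-2-oxobutyl] carbonodithioate F1. Dilauroyl peroxide, added in portions in refluxing 1,2-dichloroethane, should then give the cyclized tertiary xanthate, O-ethyl S-{5-[(5R)-5-{[tert-butyl(dimethyl)silyl]oxy}octyl]-2-methyl-1-[(4-methylphenyl)sulfonyl]-3-oxodecahydroquinolin-5-yl} carbonodithioate (cis-fused, C2, C4a and C8a as in 16, both C5 epimers) F2. Treatment of this xanthate with (Me3Si)3SiH and AIBN in PhMe at 80 °C regenerates the C5 radical in a separate operation, where the hydrogen donor can be chosen freely, and replaces the xanthate by hydrogen. The fallback comes back to the route at ketone 16.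

**Step 7 (Mitsunobu N-alkylation).** Alkylation of the hindered, only moderately acidic sulfonamide 12 may be slow, so that SN2′ attack, elimination to the diene and partial loss of configuration at the allylic carbon compete. The fallback brings in nitrogen with a small, strongly acidic nucleophile and attaches the alanine carbon afterwards by a separate SN2 step. It sets out from alcohol 10. Mitsunobu reaction with tert-butyl tosylcarbamate (PPh3, DIAD, THF) should give, with inversion, tert-butyl {(1R)-3-[(5R)-5-{[tert-butyl(dimethyl)silyl]oxy}octyl]cyclohex-2-en-1-yl}[(4-methylphenyl)sulfonyl]carbamate F3. Removal of the carbamate with Me3SiOTf and 2,6-lutidine in CH2Cl2, then MeOH, which spares the silyl ether, should give N-{(1R)-3-[(5R)-5-{[tert-butyl(dimethyl)silyl]oxy}octyl]cyclohex-2-en-1-yl}-4-methylbenzenesulfonamide F4. This sulfonamide would be alkylated (Cs2CO3, MeCN, 0 °C → rt) with methyl (2S)-2-{[(trifluoromethyl)sulfonyl]oxy}propanoate F5, made from methyl (S)-lactate with Tf2O and 2,6-lutidine in CH2Cl2 at −78 °C. SN2 inversion at the lactate carbon gives the D-alanine configuration. The fallback comes back to the route at ester 13.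

**Step 5 (enantioselective ketone reduction).** The ring carbonyl has no α-substituent, so the oxazaborolidine may differentiate the two enone faces only weakly and give low selectivity at the carbinol, with some hydroboration of the ring alkene. The fallback replaces asymmetric catalysis by a resolution. It sets out from enone 9. Luche reduction (NaBH4, CeCl3·7H2O, MeOH, 0 °C) should give 3-[(5R)-5-{[tert-butyl(dimethyl)silyl]oxy}octyl]cyclohex-2-en-1-ol as both C1 epimers F6. Lipase-catalysed acylation (Candida antarctica lipase B, vinyl acetate, hexane, rt) is expected, by the usual size rule for secondary alcohols, to acetylate the (1R) epimer to (1R)-3-[(5R)-5-{[tert-butyl(dimethyl)silyl]oxy}octyl]cyclohex-2-en-1-yl acetate F7 and leave the (1S) alcohol. After chromatographic separation the fallback comes back to the route at alcohol 10.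

## Further compounds

F1 | step 10 | O-ethyl S-[(3R)-3-({(1R)-3-[(5R)-5-{[tert-butyl(dimethyl)silyl]oxy}octyl]cyclohex-2-en-1-yl}[(4-methylphenyl)sulfonyl]amino)-2-oxobutyl] carbonodithioate | CCOC(=S)SCC(=O)[C@@H](C)N(S(=O)(=O)c1ccc(C)cc1)[C@@H]1CCCC(CCCC[C@H](O[Si](C)(C)C(C)(C)C)CCC)=C1
F2 | step 10 | O-ethyl S-{5-[(5R)-5-{[tert-butyl(dimethyl)silyl]oxy}octyl]-2-methyl-1-[(4-methylphenyl)sulfonyl]-3-oxodecahydroquinolin-5-yl} carbonodithioate (cis-fused, C2, C4a and C8a as in 16, both C5 epimers) | O=C1C[C@H]2C(SC(=S)OCC)(CCCC[C@H](O[Si](C)(C)C(C)(C)C)CCC)CCC[C@H]2N(S(=O)(=O)c2ccc(C)cc2)[C@@H]1C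
F3 | step 7 | tert-butyl {(1R)-3-[(5R)-5-{[tert-butyl(dimethyl)silyl]oxy}octyl]cyclohex-2-en-1-yl}[(4-methylphenyl)sulfonyl]carbamate | CC(C)(C)OC(=O)N(S(=O)(=O)c1ccc(C)cc1)[C@@H]1CCCC(CCCC[C@H](O[Si](C)(C)C(C)(C)C)CCC)=C1
F4 | step 7 | N-{(1R)-3-[(5R)-5-{[tert-butyl(dimethyl)silyl]oxy}octyl]cyclohex-2-en-1-yl}-4-methylbenzenesulfonamide | Cc1ccc(cc1)S(=O)(=O)N[C@@H]1CCCC(CCCC[C@H](O[Si](C)(C)C(C)(C)C)CCC)=C1
F5 | step 7 | methyl (2S)-2-{[(trifluoromethyl)sulfonyl]oxy}propanoate | C[C@H](OS(=O)(=O)C(F)(F)F)C(=O)OC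
F6 | step 5 | 3-[(5R)-5-{[tert-butyl(dimethyl)silyl]oxy}octyl]cyclohex-2-en-1-ol (both C1 epimers) | OC1CCCC(CCCC[C@H](O[Si](C)(C)C(C)(C)C)CCC)=C1
F7 | step 5 | (1R)-3-[(5R)-5-{[tert-butyl(dimethyl)silyl]oxy}octyl]cyclohex-2-en-1-yl acetate | CC(=O)O[C@@H]1CCCC(CCCC[C@H](O[Si](C)(C)C(C)(C)C)CCC)=C1
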